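**Retrosynthetic overview**
- Plakortolide R ⇒ terminal-alkene core + (E)-1-phenylbuta-1,3-diene (C13=C14, cross-metathesis, last step).
- C6 quaternary centre ⇒ C6 peroxyhemiketal + methyl (axial AlMe3 methylation of a peroxycarbenium ion, steered by C4).
- 1,2-Dioxane ring (C3–O and C6–O, both oxygens from O2) ⇒ saturated keto-lactone by photochemical γ-C–H abstraction/O2 capture; this ring is formed second.
- Keto-lactone ⇒ lactone aldehyde + oct-7-enyl Grignard; aldehyde ⇒ anti-Markovnikov oxidation of (R)-lavender lactone.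
- γ-Lactone ring (formed first, carries C4, the only purchased stereocentre) ⇒ (R)-linalool by chemoselective ozonolysis/oxidation.

Assumption: (R)-(−)-linalool is bought at ≥97% ee (this fixes the ee of the target); C1–C16 follow plakortolide numbering (C1 lactone C=O, C3/C4 ring fusion, C6 peroxy-quaternary carbon).

Step 1
Reactants: 1 (R)-(−)-linalool [(3R)-3,7-dimethylocta-1,6-dien-3-ol]
Product: 3 (R)-lavender lactone [(5R)-5-ethenyl-5-methyloxolan-2-one], via lactol 2 (not isolated)
Conditions: O3 (1.0 equiv, indicator end point), CH2Cl2, −78 °C; PPh3; then TEMPO (10 mol %), PhI(OAc)2, rt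
Reagents that add atoms: ozone, O=[O+][O-]
Why: Chemoselective ozonolysis cleaves the electron-rich trisubstituted alkene much faster than the vinyl group, the hydroxy aldehyde closes to lactol 2 and TEMPO/PhI(OAc)2 oxidises it to the γ-lactone; C4 is the untouched carbinol carbon of linalool.

Step 2
Reactants: 3 (R)-lavender lactone
Product: 4 2-[(2R)-2-methyl-5-oxooxolan-2-yl]acetaldehyde
Conditions: PdCl2(PhCN)2 (10 mol %), CuCl2·2H2O (10 mol %), AgNO2 (5 mol %), O2 (1 atm), t-BuOH/MeNO2 15:1, rt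
Reagents that add atoms: dioxygen, O=O
Why: Nitrite-modified, aldehyde-selective Wacker oxidation, in which the allylic acyloxy group and the adjacent quaternary carbon direct oxygen to the terminal carbon; no stereocentre is touched.

Step 3
Reactants: 4 2-[(2R)-2-methyl-5-oxooxolan-2-yl]acetaldehyde; 5 8-bromooct-1-ene
Product: 7 (5R)-5-(2-hydroxydec-9-en-1-yl)-5-methyloxolan-2-one (both carbinol epimers), via oct-7-en-1-ylmagnesium bromide 6 (not isolated)
Conditions: 5, Mg, THF, 40 °C; then 4, THF, −78 °C; aq. NH4Cl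
Reagents that add atoms: none
Why: Grignard 1,2-addition to the aldehyde at −78 °C is much faster than attack on the γ-lactone; the new carbinol centre is formed unselectively and is erased in step 4.

Step 4
Reactants: 7 (5R)-5-(2-hydroxydec-9-en-1-yl)-5-methyloxolan-2-one
Product: 8 (5R)-5-methyl-5-(2-oxodec-9-en-1-yl)oxolan-2-one
Conditions: Dess–Martin periodinane (1.2 equiv), CH2Cl2, 0 °C → rt
Reagents that add atoms: none
Why: Dess–Martin oxidation of the secondary alcohol under non-basic conditions avoids β-elimination of the β-acyloxy ketone.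

Step 5
Reactants: 8 (5R)-5-methyl-5-(2-oxodec-9-en-1-yl)oxolan-2-one
Product: 11 cis-fused peroxyhemiketal (4aS,7aS)-3-hydroxy-4a-methyl-3-(oct-7-en-1-yl)tetrahydro-3H-furo[3,2-c][1,2]dioxin-6(4H)-one (both C6 anomers), via triplet 1,4-biradical 9 (not isolated), via γ-hydroperoxy ketone 10 (not isolated)
Conditions: hν (300–310 nm, Pyrex), O2 (1 atm), t-BuOH/MeCN 1:1, 0.02 M, 10 °C; then Et2NH (0.3 equiv), CF3CH2OH, rt
Reagents that add atoms: dioxygen, O=O
Why: Proposed new method: n,π* excitation of the dialkyl ketone should trigger Norrish type 2 abstraction of the C3 hydrogen syn to the tether through a six-membered transition state, O2 captures biradical 9 to give hydroperoxy ketone 10 which closes to hemiketal 11, and the amine finish lets the C3–O bond equilibrate by reversible tethered 6-exo oxa-Michael addition so that only the cis ring fusion dictated by the linalool-derived C4 persists; the closest known reaction type is O2 trapping of Norrish type 2 biradicals of aryl alkyl ketones to γ-hydroperoxy ketones and 1,2-dioxan-3-ols.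

Step 6
Reactants: 11 cis-fused peroxyhemiketal
Product: 13 (3S,4aS,7aS)-3,4a-dimethyl-3-(oct-7-en-1-yl)tetrahydro-3H-furo[3,2-c][1,2]dioxin-6(4H)-one, via peroxycarbenium ion 12 (not isolated)
Conditions: AlMe3 (4 equiv), CH2Cl2, −78 °C; then TMSOTf (1.2 equiv), −78 → −40 °C; aq. NaHCO3
Reagents that add atoms: trimethylaluminium, C[Al](C)C
Why: Proposed new method: ionisation of the aluminium hemiketalate gives peroxycarbenium ion 12, whose half-chair holds the C4 lactone oxygen pseudoaxial and the C4 methyl pseudoequatorial, so methyl is delivered along the axial trajectory syn to the lactone oxygen (the opposite axial path would create a 1,3-diaxial Me/Me clash), which sets C6 with methyl cis to the lactone oxygen and the chain equatorial; the closest known reaction types are Lewis-acid substitution of cyclic peroxyketals by allylsilanes or silyl enol ethers and AlMe3 C-methylation of anomeric fluorides and acetates.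

Step 7
Reactants: 13 (3S,4aS,7aS)-3,4a-dimethyl-3-(oct-7-en-1-yl)tetrahydro-3H-furo[3,2-c][1,2]dioxin-6(4H)-one; 14 [(1E)-buta-1,3-dien-1-yl]benzene
Product: 15 plakortolide R
Conditions: second-generation Grubbs catalyst (H2IMes)(PCy3)Cl2Ru=CHPh (5 mol %), 14 (4 equiv), CH2Cl2, 40 °C
Reagents that add atoms: none
Why: Olefin cross-metathesis joins the terminal alkene to the vinyl end of the diene (the styrenyl double bond is far less reactive), releases ethene and gives the thermodynamically favoured (E,E)-diene, while the dialkyl peroxide tolerates the ruthenium carbene.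

**Compound list**
1 | (R)-(−)-linalool, (3R)-3,7-dimethylocta-1,6-dien-3-ol | C=C[C@](C)(O)CCC=C(C)C | starting material
2 | lactol, (5R)-5-ethenyl-5-methyloxolan-2-ol (both anomers) | C=C[C@@]1(C)CCC(O)O1 | intermediate
3 | (R)-lavender lactone, (5R)-5-ethenyl-5-methyloxolan-2-one | C=C[C@@]1(C)CCC(=O)O1 | intermediate
4 | 2-[(2R)-2-methyl-5-oxooxolan-2-yl]acetaldehyde | O=CC[C@@]1(C)CCC(=O)O1 | intermediate
5 | 8-bromooct-1-ene | C=CCCCCCCBr | starting material
6 | oct-7-en-1-ylmagnesium bromide | C=CCCCCCC[Mg]Br | intermediate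
7 | (5R)-5-(2-hydroxydec-9-en-1-yl)-5-methyloxolan-2-one (both carbinol epimers) | C=CCCCCCCC(O)C[C@@]1(C)CCC(=O)O1 | intermediate
8 | (5R)-5-methyl-5-(2-oxodec-9-en-1-yl)oxolan-2-one | C=CCCCCCCC(=O)C[C@@]1(C)CCC(=O)O1 | intermediate
9 | triplet 1,4-biradical (ketyl carbon C6 and lactone carbon C3) | C=CCCCCCC[C](O)C[C@@]1(C)[CH]CC(=O)O1 | intermediate
10 | γ-hydroperoxy ketone, (4S,5S)-4-hydroperoxy-5-methyl-5-(2-oxodec-9-en-1-yl)oxolan-2-one | C=CCCCCCCC(=O)C[C@]1(C)OC(=O)C[C@@H]1OO | intermediate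
11 | cis-fused peroxyhemiketal, (4aS,7aS)-3-hydroxy-4a-methyl-3-(oct-7-en-1-yl)tetrahydro-3H-furo[3,2-c][1,2]dioxin-6(4H)-one (both C6 anomers) | OC1(CCCCCCC=C)C[C@]2(C)OC(=O)C[C@@H]2OO1 | intermediate
12 | peroxycarbenium ion (C6=O+ within the dioxane ring) | [O+]1=C(CCCCCCC=C)C[C@]2(C)OC(=O)C[C@@H]2O1 | intermediate
13 | (3S,4aS,7aS)-3,4a-dimethyl-3-(oct-7-en-1-yl)tetrahydro-3H-furo[3,2-c][1,2]dioxin-6(4H)-one | C[C@]1(CCCCCCC=C)C[C@]2(C)OC(=O)C[C@@H]2OO1 | intermediate
14 | [(1E)-buta-1,3-dien-1-yl]benzene | C=C/C=C/c1ccccc1 | starting material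
15 | plakortolide R, (3S,4aS,7aS)-3,4a-dimethyl-3-[(7E,9E)-10-phenyldeca-7,9-dien-1-yl]tetrahydro-3H-furo[3,2-c][1,2]dioxin-6(4H)-one | C[C@]1(CCCCCC/C=C/C=C/c2ccccc2)C[C@]2(C)OC(=O)C[C@@H]2OO1 | target

**Step count and risks**

Total step count: 7. Longest linear sequence: 7 (from 1; 5 and 14 are bought).

The three steps most likely to fail are steps 5, 6 and 7.

First, the photochemical peroxidation (step 5, proposed new). Type 2 abstraction at the chain C9–H competes with abstraction at the lactone C3–H, O2 also quenches the ketone triplet, and the biradical can fragment, so a yield of roughly 30–40% is the realistic expectation. The fallback is known chemistry. It sets out from 3 and returns at 11: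
- α-Selenation of 3 (LiN(i-Pr)2, PhSeBr, THF, −78 °C) gives (5R)-5-ethenyl-5-methyl-3-(phenylselanyl)oxolan-2-one F1.
- Selenoxide elimination (H2O2, pyridine, CH2Cl2, 0 °C) gives the butenolide (5S)-5-ethenyl-5-methylfuran-2(5H)-one F2.
- The conditions of steps 2, 3 and 4 (with 6 made from 5 as before) take F2 to 2-[(2S)-2-methyl-5-oxo-2,5-dihydrofuran-2-yl]acetaldehyde F3, then (5S)-5-(2-hydroxydec-9-en-1-yl)-5-methylfuran-2(5H)-one F4, then the keto-butenolide (5S)-5-methyl-5-(2-oxodec-9-en-1-yl)furan-2(5H)-one F5.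
- Urea·H2O2 with Sc(OTf)3 in THF converts F5 into the perhydrate (5S)-5-(2-hydroperoxy-2-hydroxydec-9-en-1-yl)-5-methylfuran-2(5H)-one F6.
- Et2NH in CF3CH2OH closes F6 to 11 by tethered 6-exo oxa-Michael addition, which can only give the cis ring fusion.

Second, the methylation (step 6, proposed new). AlMe3 may reduce or cleave the O–O bond, the Lewis acid may trigger O–O heterolysis instead of C6–O ionisation, and the facial selectivity is predicted, not demonstrated. The fallback is known chemistry. It sets out from 11 and returns at 13: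
- TMSOTf-mediated substitution of 11 with 1-tert-butoxy-1-(trimethylsilyloxy)ethene (peroxycarbenium/silyl ketene acetal coupling along the same axial trajectory) gives tert-butyl [(3S,4aS,7aS)-4a-methyl-3-(oct-7-en-1-yl)-6-oxohexahydro-3H-furo[3,2-c][1,2]dioxin-3-yl]acetate F7.
- CF3CO2H in CH2Cl2 gives [(3S,4aS,7aS)-4a-methyl-3-(oct-7-en-1-yl)-6-oxohexahydro-3H-furo[3,2-c][1,2]dioxin-3-yl]acetic acid F8.
- DCC and N-hydroxypyridine-2-thione give the Barton ester, the 2-thioxopyridin-1(2H)-yl ester of that acid F9.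
- Visible-light photolysis of F9 with t-BuSH (Barton reductive decarboxylation) turns the CH2CO2 arm into the C6 methyl of 13.

Third, the cross-metathesis (step 7). The risks are E/Z mixtures at C13=C14, diene oligomerisation and ruthenium-induced peroxide decomposition on the most precious material. The fallback sets out from 13 and returns at 15:
- Ozonolysis of the terminal alkene (O3, CH2Cl2, −78 °C; Me2S) gives 7-[(3S,4aS,7aS)-3,4a-dimethyl-6-oxohexahydro-3H-furo[3,2-c][1,2]dioxin-3-yl]heptanal F10.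
- Horner–Wadsworth–Emmons olefination of F10 with diethyl cinnamylphosphonate (LiN(SiMe3)2, THF, −78 °C) gives the (E,E)-diene 15.

Further compounds
F1 | step 5 | (5R)-5-ethenyl-5-methyl-3-(phenylselanyl)oxolan-2-one (C3 epimers) | C=C[C@@]1(C)CC([Se]c2ccccc2)C(=O)O1
F2 | step 5 | (5S)-5-ethenyl-5-methylfuran-2(5H)-one | C=C[C@@]1(C)C=CC(=O)O1
F3 | step 5 | 2-[(2S)-2-methyl-5-oxo-2,5-dihydrofuran-2-yl]acetaldehyde | O=CC[C@@]1(C)C=CC(=O)O1
F4 | step 5 | (5S)-5-(2-hydroxydec-9-en-1-yl)-5-methylfuran-2(5H)-one (both carbinol epimers) | C=CCCCCCCC(O)C[C@@]1(C)C=CC(=O)O1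
F5 | step 5 | (5S)-5-methyl-5-(2-oxodec-9-en-1-yl)furan-2(5H)-one | C=CCCCCCCC(=O)C[C@@]1(C)C=CC(=O)O1
F6 | step 5 | (5S)-5-(2-hydroperoxy-2-hydroxydec-9-en-1-yl)-5-methylfuran-2(5H)-one | C=CCCCCCCC(O)(OO)C[C@@]1(C)C=CC(=O)O1
F7 | step 6 | tert-butyl [(3S,4aS,7aS)-4a-methyl-3-(oct-7-en-1-yl)-6-oxohexahydro-3H-furo[3,2-c][1,2]dioxin-3-yl]acetate | CC(C)(C)OC(=O)C[C@]1(CCCCCCC=C)C[C@]2(C)OC(=O)C[C@@H]2OO1
F8 | step 6 | [(3S,4aS,7aS)-4a-methyl-3-(oct-7-en-1-yl)-6-oxohexahydro-3H-furo[3,2-c][1,2]dioxin-3-yl]acetic acid | OC(=O)C[C@]1(CCCCCCC=C)C[C@]2(C)OC(=O)C[C@@H]2OO1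
F9 | step 6 | 2-thioxopyridin-1(2H)-yl [(3S,4aS,7aS)-4a-methyl-3-(oct-7-en-1-yl)-6-oxohexahydro-3H-furo[3,2-c][1,2]dioxin-3-yl]acetate (Barton ester) | S=c1ccccn1OC(=O)C[C@]1(CCCCCCC=C)C[C@]2(C)OC(=O)C[C@@H]2OO1
F10 | step 7 | 7-[(3S,4aS,7aS)-3,4a-dimethyl-6-oxohexahydro-3H-furo[3,2-c][1,2]dioxin-3-yl]heptanal | C[C@]1(CCCCCCC=O)C[C@]2(C)OC(=O)C[C@@H]2OO1
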